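The trap is setting two flasks side by side at equal times. Monday's flask, seeded with target, gains more from 2.6 min to 9.3 min than unseeded Sunday's (autocatalysis), so at equal times a flask that is ahead has a lift from its own target on top of the partner's effect. Compare them at equal shares of the substrate charge made into target instead.

| setting | Sunday's | Monday's | Saturday's | Wednesday's |
|---|---|---|---|---|
| substrate | 0.100 M | 0.100 M | 0.100 M | 0.100 M |
| partner | 0.120 M | 0.120 M | 0.360 M | 0.870 M |
| target |  | 0.0500 M |  |  |
| time |  |  |  | 64 min |

| Sunday's run: time / min | Sunday's run: [target] / M | Monday's run: time / min | Monday's run: [target] / M | Saturday's run: time / min | Saturday's run: [target] / M |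
|---|---|---|---|---|---|
| 2.6 | 3 × 10⁻⁴ | 2.6 | 0.0524 | 2.6 | 2 × 10⁻⁴ |
| 4.9 | 9 × 10⁻⁴ | 4.9 | 0.0557 | 4.9 | 0.0015 |
| 9.3 | 0.0018 | 9.3 | 0.0605 | 9.3 | 0.0041 |
| 18 | 0.0068 | 18 | 0.0713 | 18 | 0.0128 |
| 34 | 0.0188 | 34 | 0.0900 | 34 | 0.0355 |
| 64 | 0.0443 | 64 | 0.1142 | 64 | 0.0734 |

(scatter of a reading: 3 × 10⁻⁴ M)

- Overall: substrate + partner -> target.
- Constant volume, constant temperature.
- Bound and free are read together.
- An order is taken over about fifteen percent of the charge, up and down.

- the exponent of [partner] in the starting rate at the charge of the Sunday's run (at the point where two percent of the substrate have become target)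
- target in the Wednesday's run at 64 min, as a share of the substrate charged

Here is the ladder, in share of the substrate charge made per minute, fastest first:

Saturday, 34 min to 64 min: 0.0126 min⁻¹

Monday, 2.6 min to 9.3 min, seeded with half a charge of target: 0.0121 min⁻¹

Sunday, 34 min to 64 min: 0.00850 min⁻¹

Sunday, 2.6 min to 9.3 min: 0.00224 min⁻¹

Sunday's flask therefore runs 3.79 times faster late than early, and seeded Monday starts faster than unseeded Sunday. So I match shares. Saturday made 35.5 % by 34 min, and Sunday, interpolated, reaches that share at:

53.6 min, a speed-up of 1.58

clock exponent = ln(speed-up) / ln(partner ratio) = 0.415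

This last number is the clock exponent: the logarithm of the speed-up at equal share over the logarithm of the partner ratio. I take it as my order too. Wednesday's 64 min then counts as this many Saturday minutes:

Saturday minutes = 92.3 min

Saturday's ln(made/left) climbs 0.0537 min⁻¹. Extended from its last reading, that gives:

Wednesday's share = 92.7 %

Saturday's slope read steeper from 18 min to 34 min, so this figure may lean high.

The forecast puts the order at 0.5 (0.35 to 0.7) and Wednesday's share at 85 % (78 % to 92 %), holding that “the clock should run about 1.25 times faster than Saturday's”. Its order stands above my 0.415, and its share below my 92.7 %.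

Wednesday's flask gives 92.8 %, and the order at Sunday's charge is 0.36, below the clock exponent of 0.415 read between Sunday's and Saturday's partner.

    substrate ⇌ intermediate (0.01452 min⁻¹, 0.004392 min⁻¹)
    intermediate + partner → target (0.5538 M⁻¹ min⁻¹)
    2 partner ⇌ idle reagent dimer, settled at all times (6.980 M⁻¹)
    substrate + partner + target → 2 target (3.108 M⁻² min⁻¹)

Saturday's line, extended, reaches Wednesday's share at 92.8 min, against the 92.3 min the exponent gave. Take the half-time, when target made reaches half the substrate charged. Sunday's 72.4 min, divided by the partner ratio raised to 0.415, gives 45.9 min for Saturday, whose own half-time is 43.8 min.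

The runs are simulated with constants of no real substance; the scatter is artificial.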